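**Retrosynthetic overview**

1. Target ⇐ enol O‑methylation and formylation of a C4 acetyl group; C7 carbinol by equatorial methyl addition to a C7 ketone; C1 ketone and C2 carbinol by hydroxyl‑directed dihydroxylation and oxidation of a C1=C2 alkene.
2. Rings A and B close in one operation: intramolecular Diels–Alder reaction of a (Z)‑1‑siloxy‑1,3‑diene with a tethered α‑methyl enamide (ring B closes through the tether as ring A forms). The C5 methyl stereocentre controls C3, C4, C4a and C8a.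
3. Key C8a–C1 bond: nickel‑catalysed electroreductive acyl–allyl coupling of a β‑hydroxy thioester with an (E)‑allylic bromide. It gives the skipped (β,γ) enone needed for regiodefined dienol ether formation.
4. Thioester from methyl (R)‑3‑hydroxy‑2‑methylpropanoate (C5 stereocentre); allylic bromide from (S)‑2‑methylbutan‑1‑ol (sec‑butyl stereocentre).

Assumption: the SMILES is read as the (2S,3R,4S,4aR,5R,7R,8aR) enantiomer with an (S)‑butan‑2‑yl group; for bicyclic compounds the ring locants are those of the target (C1 = ring C=O, C8a = carbinol ring‑fusion carbon) and β is the face of the 8a‑oxygen.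

**Step 1**
Reactants: 1 methyl (R)‑3‑hydroxy‑2‑methylpropanoate
Product: 2 methyl (S)‑3‑iodo‑2‑methylpropanoate
Conditions: I2, PPh3, imidazole, CH2Cl2, 0 °C → rt
Reagents that add atoms: iodine, II
Why: Appel‑type iodination is an SN2 displacement at the primary CH2 carbon, so the adjacent stereocentre is untouched (the descriptor changes only through CIP priority).

**Step 2**
Reactants: 2 methyl (S)‑3‑iodo‑2‑methylpropanoate
Product: 4 methyl (R)‑2‑methylpent‑4‑enoate, via alkylzinc iodide 3 (not isolated)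
Conditions: Zn dust (activated), DMF, rt; then CH2=CHBr, Pd2(dba)3 (2.5 mol%), P(o‑tol)3 (10 mol%), THF, rt → 40 °C
Reagents that add atoms: bromoethene, C=CBr; zinc, [Zn] (present only in 3)
Why: Zinc inserts into the primary C–I bond to give a β‑zincio ester whose stereocentre is β to the metal and therefore configurationally safe, and Negishi cross‑coupling with bromoethene then installs the terminal alkene.

**Step 3**
Reactants: 4 methyl (R)‑2‑methylpent‑4‑enoate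
Product: 6 (2E,4R)‑N‑methoxy‑N,2,4‑trimethylhepta‑2,6‑dienamide, via (R)‑2‑methylpent‑4‑enal 5 (not isolated)
Conditions: (i‑Bu)2AlH (1.05 equiv), CH2Cl2, −78 °C; MeOH quench; then Ph3P=C(Me)C(O)N(OMe)Me, CH2Cl2, 40 °C
Reagents that add atoms: N‑methoxy‑N‑methyl‑2‑(triphenyl‑λ5‑phosphanylidene)propanamide, CON(C)C(=O)C(C)=P(c1ccccc1)(c1ccccc1)c1ccccc1
Why: Partial ester reduction at −78 °C stops at the aldehyde, which is olefinated without isolation by a base‑free Wittig reaction with the stabilised α‑methyl ylide, giving the (E)‑trisubstituted enamide without epimerising the α‑methyl aldehyde.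

**Step 4**
Reactants: 6 (2E,4R)‑N‑methoxy‑N,2,4‑trimethylhepta‑2,6‑dienamide
Product: 8 (2E,4R)‑N‑methoxy‑N,2,4‑trimethyl‑6‑oxohex‑2‑enamide, via 1,2,4‑trioxolane 7 (not isolated)
Conditions: O3, CH2Cl2, −78 °C (1.0 equiv, stopped at first excess); then PPh3, −78 °C → rt
Reagents that add atoms: ozone, [O-][O+]=O
Why: Ozonolysis with reductive work‑up cleaves only the electron‑rich monosubstituted alkene, because the electron‑poor trisubstituted enamide reacts far more slowly with ozone.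

**Step 5**
Reactants: 8 (2E,4R)‑N‑methoxy‑N,2,4‑trimethyl‑6‑oxohex‑2‑enamide
Product: 9 S‑phenyl (5R,6E)‑3‑hydroxy‑8‑[methoxy(methyl)amino]‑5,7‑dimethyl‑8‑oxooct‑6‑enethioate (C3 epimers)
Conditions: CH3C(O)SPh, LiN(i‑Pr)2, THF, −78 °C; then 8; AcOH, −78 °C
Reagents that add atoms: S‑phenyl ethanethioate, CC(=O)Sc1ccccc1
Why: Lithium enolate aldol addition to the aldehyde is fast at −78 °C and chemoselective over the enamide; the new carbinol centre (future C7) is an inconsequential epimer mixture because it is oxidised later.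

**Step 6**
Reactants: 10 (S)‑2‑methylbutan‑1‑ol
Product: 12 ethyl (2E,4S)‑2,4‑dimethylhex‑2‑enoate, via (S)‑2‑methylbutanal 11 (not isolated)
Conditions: TEMPO (10 mol%), PhI(OAc)2, CH2Cl2, rt; then Ph3P=C(Me)CO2Et, rt
Reagents that add atoms: ethyl 2‑(triphenyl‑λ5‑phosphanylidene)propanoate, CCOC(=O)C(C)=P(c1ccccc1)(c1ccccc1)c1ccccc1
Why: The non‑basic TEMPO oxidation gives the epimerisable aldehyde, which the in situ Wittig olefination traps at once as the (E)‑enoate with the sec‑butyl stereocentre intact.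

**Step 7**
Reactants: 12 ethyl (2E,4S)‑2,4‑dimethylhex‑2‑enoate
Product: 13 (2E,4S)‑2,4‑dimethylhex‑2‑en‑1‑ol
Conditions: (i‑Bu)2AlH (2.2 equiv), CH2Cl2, −78 → 0 °C
Reagents that add atoms: none
Why: 1,2‑Reduction of the enoate by the aluminium hydride gives the allylic alcohol without touching the alkene geometry or the stereocentre.

**Step 8**
Reactants: 13 (2E,4S)‑2,4‑dimethylhex‑2‑en‑1‑ol
Product: 14 (2E,4S)‑1‑bromo‑2,4‑dimethylhex‑2‑ene
Conditions: CBr4, PPh3, CH2Cl2, 0 °C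
Reagents that add atoms: tetrabromomethane, BrC(Br)(Br)Br
Why: Appel bromination is an SN2 displacement at the primary allylic carbon that keeps the E alkene and the remote stereocentre.

**Step 9**
Reactants: 9 S‑phenyl (5R,6E)‑3‑hydroxy‑8‑[methoxy(methyl)amino]‑5,7‑dimethyl‑8‑oxooct‑6‑enethioate; 14 (2E,4S)‑1‑bromo‑2,4‑dimethylhex‑2‑ene
Product: 15 (2E,4R,10E,12S)‑6‑hydroxy‑N‑methoxy‑N,2,4,10,12‑pentamethyl‑8‑oxotetradeca‑2,10‑dienamide (C6 epimers)
Conditions: NiBr2(dme) (10 mol%), 4,4′‑di‑tert‑butyl‑2,2′‑bipyridine (12 mol%), Bu4NBr, DMA, rt; undivided cell, Zn anode, carbon‑felt cathode, constant current (5 mA, 2.2 F/mol); 14 (1.8 equiv); aq. HCl work‑up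
Reagents that add atoms: none
Why: Proposed new method: nickel‑electrocatalysed reductive acyl–allyl cross‑electrophile coupling of an S‑aryl β‑hydroxy thioester with a 2‑substituted allylic bromide. Cathodically generated zerovalent nickel adds to 14 to give a syn‑η3‑allylnickel bromide that keeps the E geometry; after one‑electron reduction it inserts into the C(acyl)–S bond of 9, and reductive elimination at the unhindered CH2 terminus forges the C8a–C1 bond as a non‑conjugated β,γ‑enone, while zinc ions from the sacrificial anode trap thiophenolate. The closest known reaction types are the nickel‑catalysed electroreductive coupling of acid chlorides with allylic halides and the chemical nickel‑catalysed thioester–alkyl halide ketone synthesis.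

**Step 10**
Reactants: 15 (2E,4R,10E,12S)‑6‑hydroxy‑N‑methoxy‑N,2,4,10,12‑pentamethyl‑8‑oxotetradeca‑2,10‑dienamide
Product: 17 bis(trimethylsilyl) ether cycloadduct (N‑methoxy‑N‑methyl amide; C1=C2 alkene; trans‑fused; C7 epimers), via siloxytriene 16 (not isolated)
Conditions: Me3SiOTf (3 equiv), Et3N (5 equiv), CH2Cl2, −78 → 0 °C; then toluene (0.01 M), BHT, 160 °C, sealed tube
Reagents that add atoms: trimethylsilyl trifluoromethanesulfonate, C[Si](C)(C)OS(=O)(=O)C(F)(F)F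
Why: Soft enolisation silylates the hydroxyl and removes the doubly activated allylic C9–H to give the (8Z,10E)‑1‑siloxydiene (OSiMe3 cis to C10 avoids allylic strain); the thermal intramolecular Diels–Alder reaction then passes through the chair‑like, amide‑endo transition state with the Roche‑derived methyl group equatorial, giving the trans‑fused decalin and setting C3, C4, C4a and C8a relative to C5.

**Step 11**
Reactants: 17 bis(trimethylsilyl) ether cycloadduct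
Product: 19 4‑acetyl‑3‑[(2S)‑butan‑2‑yl]‑2,4,5‑trimethyl‑3,4,4a,5,6,7,8,8a‑octahydronaphthalene‑7,8a‑diol (C7 epimers), via disilyl methyl ketone 18 (not isolated)
Conditions: MeLi (3 equiv), THF, −78 → 0 °C; then MeOH, K2CO3, rt
Reagents that add atoms: methyllithium, [Li]C
Why: Weinreb ketone synthesis: MeLi adds once to the N‑methoxy amide to give a stable lithium chelate, and base‑catalysed methanolysis then releases the methyl ketone and cleaves both silyl ethers without acid, which protects the tertiary allylic 8a‑alcohol from ionisation.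

**Step 12**
Reactants: 19 4‑acetyl‑3‑[(2S)‑butan‑2‑yl]‑2,4,5‑trimethyl‑3,4,4a,5,6,7,8,8a‑octahydronaphthalene‑7,8a‑diol
Product: 20 4‑acetyl‑3‑[(2S)‑butan‑2‑yl]‑2,4,5‑trimethyldecahydronaphthalene‑1,2,7,8a‑tetrol (1β,2β‑diol; C7 epimers)
Conditions: OsO4 (1.05 equiv), TMEDA, CH2Cl2, −78 °C; then aq. Na2SO3, THF, rt
Reagents that add atoms: osmium tetroxide, O=[Os](=O)(=O)=O
Why: Hydroxyl‑directed (Donohoe) syn‑dihydroxylation: the OsO4–TMEDA complex is hydrogen‑bonded by the allylic 8a‑OH and adds to the β face, which is also the face opposite the adjacent α‑sec‑butyl group, so the C2 carbinol is set syn to the 8a‑OH.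

**Step 13**
Reactants: 20 4‑acetyl‑3‑[(2S)‑butan‑2‑yl]‑2,4,5‑trimethyldecahydronaphthalene‑1,2,7,8a‑tetrol
Product: 21 (2S,3R,4S,4aR,5R,8aR)‑4‑acetyl‑3‑[(2S)‑butan‑2‑yl]‑2,8a‑dihydroxy‑2,4,5‑trimethylhexahydronaphthalene‑1,7(2H,8H)‑dione
Conditions: IBX (4 equiv), DMSO, 40 °C
Reagents that add atoms: none
Why: IBX oxidation converts both secondary alcohols (C1 and C7) into ketones, leaves the tertiary alcohols alone and does not cleave the 1,2‑diol, so the C7 epimers converge.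

**Step 14**
Reactants: 21 (2S,3R,4S,4aR,5R,8aR)‑4‑acetyl‑3‑[(2S)‑butan‑2‑yl]‑2,8a‑dihydroxy‑2,4,5‑trimethylhexahydronaphthalene‑1,7(2H,8H)‑dione
Product: 22 (2S,3R,4S,4aR,5R,7R,8aR)‑4‑acetyl‑3‑[(2S)‑butan‑2‑yl]‑2,7,8a‑trihydroxy‑2,4,5,7‑tetramethyloctahydronaphthalen‑1(2H)‑one
Conditions: MeMgBr (4 equiv), CeCl3, THF, −78 °C; then H2O
Reagents that add atoms: methylmagnesium bromide, C[Mg]Br
Why: Grignard addition is chemoselective for the unhindered C7 cyclohexanone over the C1 ketone (flanked by two fully substituted alkoxide carbons) and the neopentyl‑type acetyl group, and the axial 8a‑O–Mg substituent blocks axial attack, so methyl enters equatorially and gives the axial (β) C7 alcohol.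

**Step 15**
Reactants: 22 (2S,3R,4S,4aR,5R,7R,8aR)‑4‑acetyl‑3‑[(2S)‑butan‑2‑yl]‑2,7,8a‑trihydroxy‑2,4,5,7‑tetramethyloctahydronaphthalen‑1(2H)‑one
Product: 23 (2S,3R,4S,4aR,5R,7R,8aR)‑3‑[(2S)‑butan‑2‑yl]‑2,7,8a‑trihydroxy‑2,4,5,7‑tetramethyl‑4‑(3‑oxopropanoyl)octahydronaphthalen‑1(2H)‑one (mainly the hydroxymethylene enol)
Conditions: LiN(SiMe3)2 (5.5 equiv), THF, −78 °C; HCO2CH2CF3, −78 → −20 °C; aq. HCl
Reagents that add atoms: 2,2,2‑trifluoroethyl formate, O=COCC(F)(F)F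
Why: Crossed Claisen formylation is regiospecific because the acetyl CH3 is the only enolisable position (C1 has no α‑hydrogen), and the reactive formate allows low temperature, which avoids α‑ketol rearrangement.

**Step 16**
Reactants: 23 (2S,3R,4S,4aR,5R,7R,8aR)‑3‑[(2S)‑butan‑2‑yl]‑2,7,8a‑trihydroxy‑2,4,5,7‑tetramethyl‑4‑(3‑oxopropanoyl)octahydronaphthalen‑1(2H)‑one
Product: 24 (2S,3R,4S,4aR,5R,7R,8aR)‑3‑[(2S)‑butan‑2‑yl]‑2,7,8a‑trihydroxy‑4‑[(2E)‑3‑methoxyprop‑2‑enoyl]‑2,4,5,7‑tetramethyloctahydronaphthalen‑1(2H)‑one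
Conditions: Me3SiCHN2, MeOH/toluene, 0 °C
Reagents that add atoms: (trimethylsilyl)diazomethane, C[Si](C)(C)C=[N+]=[N-]
Why: Enol O‑methylation by diazomethane released in situ affects only the acidic hydroxymethylene enol, giving the (E)‑β‑methoxy enone and leaving the three tertiary alcohols untouched.

**Compound list**

1 | methyl (R)‑3‑hydroxy‑2‑methylpropanoate | COC(=O)[C@H](C)CO | starting material
2 | methyl (S)‑3‑iodo‑2‑methylpropanoate | COC(=O)[C@H](C)CI | intermediate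
3 | [(2S)‑3‑methoxy‑2‑methyl‑3‑oxopropyl]zinc iodide | COC(=O)[C@H](C)C[Zn]I | intermediate
4 | methyl (R)‑2‑methylpent‑4‑enoate | COC(=O)[C@H](C)CC=C | intermediate
5 | (R)‑2‑methylpent‑4‑enal | O=C[C@H](C)CC=C | intermediate
6 | (2E,4R)‑N‑methoxy‑N,2,4‑trimethylhepta‑2,6‑dienamide | CON(C)C(=O)/C(C)=C/[C@H](C)CC=C | intermediate
7 | (2E,4R)‑N‑methoxy‑N,2,4‑trimethyl‑5‑(1,2,4‑trioxolan‑3‑yl)pent‑2‑enamide | CON(C)C(=O)/C(C)=C/[C@H](C)CC1OCOO1 | intermediate
8 | (2E,4R)‑N‑methoxy‑N,2,4‑trimethyl‑6‑oxohex‑2‑enamide | CON(C)C(=O)/C(C)=C/[C@H](C)CC=O | intermediate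
9 | S‑phenyl (5R,6E)‑3‑hydroxy‑8‑[methoxy(methyl)amino]‑5,7‑dimethyl‑8‑oxooct‑6‑enethioate (C3 epimers) | CON(C)C(=O)/C(C)=C/[C@H](C)CC(O)CC(=O)Sc1ccccc1 | intermediate
10 | (S)‑2‑methylbutan‑1‑ol | CC[C@H](C)CO | starting material
11 | (S)‑2‑methylbutanal | CC[C@H](C)C=O | intermediate
12 | ethyl (2E,4S)‑2,4‑dimethylhex‑2‑enoate | CC[C@H](C)/C=C(\C)C(=O)OCC | intermediate
13 | (2E,4S)‑2,4‑dimethylhex‑2‑en‑1‑ol | CC[C@H](C)/C=C(\C)CO | intermediate
14 | (2E,4S)‑1‑bromo‑2,4‑dimethylhex‑2‑ene | CC[C@H](C)/C=C(\C)CBr | intermediate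
15 | (2E,4R,10E,12S)‑6‑hydroxy‑N‑methoxy‑N,2,4,10,12‑pentamethyl‑8‑oxotetradeca‑2,10‑dienamide (C6 epimers) | CON(C)C(=O)/C(C)=C/[C@H](C)CC(O)CC(=O)C/C(C)=C/[C@@H](C)CC | intermediate
16 | (2E,4R,8Z,10E,12S)‑N‑methoxy‑N,2,4,10,12‑pentamethyl‑6,8‑bis(trimethylsilyloxy)tetradeca‑2,8,10‑trienamide (C6 epimers) | CON(C)C(=O)/C(C)=C/[C@H](C)CC(O[Si](C)(C)C)C/C(O[Si](C)(C)C)=C/C(C)=C/[C@@H](C)CC | intermediate
17 | 3‑[(2S)‑butan‑2‑yl]‑N‑methoxy‑N,2,4,5‑tetramethyl‑7,8a‑bis(trimethylsilyloxy)‑3,4,4a,5,6,7,8,8a‑octahydronaphthalene‑4‑carboxamide (target locants; trans‑fused; 8a‑O, 4‑CH3, 3‑H β; 4a‑H, 5‑CH3, 3‑sec‑butyl, 4‑carboxamide α; C7 epimers) | CC[C@H](C)[C@@H]1[C@](C)(C(=O)N(C)OC)[C@H]2[C@H](C)CC(O[Si](C)(C)C)C[C@]2(O[Si](C)(C)C)C=C1C | intermediate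
18 | 4‑acetyl‑3‑[(2S)‑butan‑2‑yl]‑2,4,5‑trimethyl‑7,8a‑bis(trimethylsilyloxy)‑3,4,4a,5,6,7,8,8a‑octahydronaphthalene (configured as 17) | CC[C@H](C)[C@@H]1[C@](C)(C(C)=O)[C@H]2[C@H](C)CC(O[Si](C)(C)C)C[C@]2(O[Si](C)(C)C)C=C1C | intermediate
19 | 4‑acetyl‑3‑[(2S)‑butan‑2‑yl]‑2,4,5‑trimethyl‑3,4,4a,5,6,7,8,8a‑octahydronaphthalene‑7,8a‑diol (configured as 17; C7 epimers) | CC[C@H](C)[C@@H]1[C@](C)(C(C)=O)[C@H]2[C@H](C)CC(O)C[C@]2(O)C=C1C | intermediate
20 | 4‑acetyl‑3‑[(2S)‑butan‑2‑yl]‑2,4,5‑trimethyldecahydronaphthalene‑1,2,7,8a‑tetrol (1‑OH, 2‑OH, 8a‑OH β; 2‑CH3 α; C7 epimers) | CC[C@H](C)[C@@H]1[C@](C)(C(C)=O)[C@H]2[C@H](C)CC(O)C[C@]2(O)[C@@H](O)[C@@]1(C)O | intermediate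
21 | (2S,3R,4S,4aR,5R,8aR)‑4‑acetyl‑3‑[(2S)‑butan‑2‑yl]‑2,8a‑dihydroxy‑2,4,5‑trimethylhexahydronaphthalene‑1,7(2H,8H)‑dione | CC[C@H](C)[C@@H]1[C@](C)(C(C)=O)[C@H]2[C@H](C)CC(=O)C[C@]2(O)C(=O)[C@@]1(C)O | intermediate
22 | (2S,3R,4S,4aR,5R,7R,8aR)‑4‑acetyl‑3‑[(2S)‑butan‑2‑yl]‑2,7,8a‑trihydroxy‑2,4,5,7‑tetramethyloctahydronaphthalen‑1(2H)‑one | CC[C@H](C)[C@@H]1[C@](C)(C(C)=O)[C@H]2[C@H](C)C[C@@](C)(O)C[C@]2(O)C(=O)[C@@]1(C)O | intermediate
23 | (2S,3R,4S,4aR,5R,7R,8aR)‑3‑[(2S)‑butan‑2‑yl]‑2,7,8a‑trihydroxy‑2,4,5,7‑tetramethyl‑4‑(3‑oxopropanoyl)octahydronaphthalen‑1(2H)‑one | CC[C@H](C)[C@@H]1[C@](C)(C(=O)CC=O)[C@H]2[C@H](C)C[C@@](C)(O)C[C@]2(O)C(=O)[C@@]1(C)O | intermediate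
24 | (2S,3R,4S,4aR,5R,7R,8aR)‑3‑[(2S)‑butan‑2‑yl]‑2,7,8a‑trihydroxy‑4‑[(2E)‑3‑methoxyprop‑2‑enoyl]‑2,4,5,7‑tetramethyloctahydronaphthalen‑1(2H)‑one | CC[C@H](C)[C@@H]1[C@](C)(C(=O)/C=C/OC)[C@H]2[C@H](C)C[C@@](C)(O)C[C@]2(O)C(=O)[C@@]1(C)O | target

**Step count**

Total: 16 steps. Longest linear sequence: 13 steps (steps 1–5 and 9–16).

**Three steps most likely to fail**

Step 9 (proposed new electrochemical coupling). Risks are allyl–allyl homocoupling, S‑allylation of the released thiophenolate, syn/anti scrambling of the allylnickel (E/Z erosion) and sluggish C–S activation. The fallback is known sulfone chemistry; it sets out from 9 and 14 and returns to the route at 15. Compound 9 is silylated (Et3SiCl, imidazole, DMF) to the triethylsilyl ether F1. Bromide 14 and PhSO2Na (DMF, rt) give the allylic sulfone F2. F2 (2.1 equiv) is lithiated with n‑BuLi (THF, −78 °C) and acylated by F1 to give the β‑keto sulfone F3. SmI2 (THF/MeOH, −78 °C) removes the sulfonyl group with kinetic α‑protonation, giving the silyl‑protected skipped enone F4, and HF·pyridine (THF, 0 °C) then gives 15.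

Step 10 (silylation and intramolecular Diels–Alder reaction). Risks are an unfavourable Z/E ratio of the dienol ether, the weak amide dienophile, formation of the exo (cis‑fused) adduct and loss of the silyl ethers at 160 °C. The fallback changes the diene class and the mode of activation; it sets out from 15 and returns at 19. Compound 15 is treated with LiN(SiMe3)2 (2.2 equiv, THF, −78 °C) and Ac2O to give the acid‑stable dienyl diacetate F5 (C6 acetate and (8Z)‑enol acetate). EtAlCl2 (CH2Cl2, −40 → 0 °C) chelates the N‑methoxy amide and promotes the cycloaddition at low temperature to the diacetate cycloadduct F6. Excess MeLi (THF, −78 → 0 °C) cleaves both acetates and converts the amide into the methyl ketone, giving 19.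

Step 14 (chemo‑ and stereoselective methyl addition). Risks are competing addition at the acetyl or C1 ketone and retro‑aldol opening of the β‑hydroxy ketone. The fallback reorders the end game so that C7 is methylated before the C1 ketone exists; it sets out from 19 and returns at 22. Dess–Martin periodinane oxidises the only secondary alcohol of 19 to the C7 ketone F7. MeMgBr/CeCl3 (THF, −78 °C) gives the C7 methyl carbinol F8, with only the hindered acetyl group competing. OsO4/TMEDA dihydroxylation gives the tetrol F9, and IBX oxidises its single secondary alcohol to give 22.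

**Further compounds**

F1 | step 9 | S‑phenyl (5R,6E)‑8‑[methoxy(methyl)amino]‑5,7‑dimethyl‑8‑oxo‑3‑(triethylsilyloxy)oct‑6‑enethioate | CON(C)C(=O)/C(C)=C/[C@H](C)CC(O[Si](CC)(CC)CC)CC(=O)Sc1ccccc1
F2 | step 9 | [(2E,4S)‑2,4‑dimethylhex‑2‑en‑1‑yl]sulfonylbenzene | CC[C@H](C)/C=C(\C)CS(=O)(=O)c1ccccc1
F3 | step 9 | (2E,4R,10E,12S)‑N‑methoxy‑N,2,4,10,12‑pentamethyl‑8‑oxo‑9‑(phenylsulfonyl)‑6‑(triethylsilyloxy)tetradeca‑2,10‑dienamide | CON(C)C(=O)/C(C)=C/[C@H](C)CC(O[Si](CC)(CC)CC)CC(=O)C(S(=O)(=O)c1ccccc1)/C(C)=C/[C@@H](C)CC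
F4 | step 9 | (2E,4R,10E,12S)‑N‑methoxy‑N,2,4,10,12‑pentamethyl‑8‑oxo‑6‑(triethylsilyloxy)tetradeca‑2,10‑dienamide | CON(C)C(=O)/C(C)=C/[C@H](C)CC(O[Si](CC)(CC)CC)CC(=O)C/C(C)=C/[C@@H](C)CC
F5 | step 10 | (2E,4R,8Z,10E,12S)‑1‑[methoxy(methyl)amino]‑2,4,10,12‑tetramethyl‑1‑oxotetradeca‑2,8,10‑triene‑6,8‑diyl diacetate | CON(C)C(=O)/C(C)=C/[C@H](C)CC(OC(C)=O)C/C(OC(C)=O)=C/C(C)=C/[C@@H](C)CC
F6 | step 10 | 3‑[(2S)‑butan‑2‑yl]‑4‑[methoxy(methyl)carbamoyl]‑2,4,5‑trimethyl‑3,4,4a,5,6,7,8,8a‑octahydronaphthalene‑7,8a‑diyl diacetate (configured as 17) | CC[C@H](C)[C@@H]1[C@](C)(C(=O)N(C)OC)[C@H]2[C@H](C)CC(OC(C)=O)C[C@]2(OC(C)=O)C=C1C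
F7 | step 14 | 4‑acetyl‑3‑[(2S)‑butan‑2‑yl]‑8a‑hydroxy‑2,4,5‑trimethyl‑4,4a,5,6,8,8a‑hexahydronaphthalen‑7(3H)‑one (configured as 19) | CC[C@H](C)[C@@H]1[C@](C)(C(C)=O)[C@H]2[C@H](C)CC(=O)C[C@]2(O)C=C1C
F8 | step 14 | 4‑acetyl‑3‑[(2S)‑butan‑2‑yl]‑2,4,5,7‑tetramethyl‑3,4,4a,5,6,7,8,8a‑octahydronaphthalene‑7,8a‑diol (7‑OH β) | CC[C@H](C)[C@@H]1[C@](C)(C(C)=O)[C@H]2[C@H](C)C[C@@](C)(O)C[C@]2(O)C=C1C
F9 | step 14 | 4‑acetyl‑3‑[(2S)‑butan‑2‑yl]‑2,4,5,7‑tetramethyldecahydronaphthalene‑1,2,7,8a‑tetrol (1‑OH, 2‑OH, 7‑OH, 8a‑OH β) | CC[C@H](C)[C@@H]1[C@](C)(C(C)=O)[C@H]2[C@H](C)C[C@@](C)(O)C[C@]2(O)[C@@H](O)[C@@]1(C)O
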